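Time one round of the catalyst before you ask about orders.

| flask | substrate | partner | protic impurity | free catalyst | stray impurity | remark |
|---|---|---|---|---|---|---|
| Saturday's | 0.020 M | 0.10 M | 6 mM | 1 mM | 0.17 mM | the very flask that is asked about, followed so far |
| Wednesday's | 0.020 M | 0.10 M | 12 mM | 1 mM | 0.17 mM | run made earlier |
| flask | 0.020 M | 0.100 M | 6.00 mM | 1.0 mM | 0.17 mM |  |

| Saturday's: time / h | Saturday's: product / % | Wednesday's: time / h | Wednesday's: product / % |
|---|---|---|---|
| 0.200 | 4 | 0.417 | 8 |
| 0.500 | 10 | 1.33 | 29 |
| 1.00 | 24 | 2.50 | 49 |
| 2.50 | 54 | 4.00 | 70 |

(scatter of a reading: 1.5 percentage points)

1. apparent order in free catalyst when 30% of the substrate are converted (percent change of the rate of making product for one percent more free catalyst charged)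
2. apparent order in partner when 30% of the substrate are converted (percent change of the rate of making product for one percent more partner charged)
3. factor on the rate of making product when 30% of the substrate are converted if partner is charged twice over

- on the list of suspects stand: partner + protic impurity -> quenched reagent; partner + catalyst intermediate A -> catalyst intermediate B; free catalyst + stray impurity -> spent catalyst; catalyst intermediate B -> free catalyst + product; substrate + free catalyst -> catalyst intermediate A
- no earlier run changes the charge of free catalyst; that part of a forecast is a guess
- no earlier run changes the charge of partner; that part of a forecast is a guess

If the stray impurity takes catalyst one for one, Saturday's flask keeps 0.830 mM of working catalyst. Between 1.00 h and 2.50 h the readings of that flask give a rate of making product of 4.00 mM/h. Divide the first by the second and you get 12.4 min. Call this the round time (turnover time), the average time one working catalyst needs to make one product.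

A round is a sum of waits, and the wait for partner goes as one over c(partner). So, at a fixed conversion and with the other charges held, the order in partner is the share of the round spent on that wait, times charge over what is left. If the protic impurity takes partner one for one, Saturday's flask has 88.0 mM of partner left at 30% conversion, which makes that factor 1.14.

But can Wednesday's run give the share? Its flask has 82.0 mM left, 6.82% less. Its rate, read at matching conversion, carries a scatter of 10.6%. So I commit to the rule and to no share from that pair.

The forecast takes that pair as a hint that “the partner step carries much of the resistance”. It gives 1.15 for the order in free catalyst, 0.6 for the order in partner and 1.4 for the doubling factor.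

    partner + protic impurity → quenched reagent (k = 2.10 /M/min)
    partner + catalyst intermediate A → catalyst intermediate B (k = 3.40 /M/min)
    free catalyst + stray impurity → spent catalyst (k = 980 /M/min)
    catalyst intermediate B → free catalyst + product (k = 1.00 /min)
    substrate + free catalyst → catalyst intermediate A (k = 9.70 /M/min)

The flask gives 1.2, 0.32 and 1.18 in the same order, so the order in partner stands below the forecast's. With partner charged twice over, the rate at 30% conversion is higher by a factor of 1.18. With 88.0 mM of partner, the wait in Saturday's flask is 3.34 min, against the round of 12.4 min read from that flask's readings, a share of 0.268. Times the factor, that gives 0.305. In Wednesday's flask, with 82.0 mM of partner at that conversion, the wait is longer by 0.245 min, which is 1.98% of Saturday's round.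

(All runs stem from a simulated flask on assumed constants; scatter was added.)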